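**Retrosynthetic overview**
- The 2H-pyran ring of the chromene is opened last-ring-first to an aryl 1,1-dimethylpropargyl ether (thermal dearomative propargyl Claisen / 1,5-H shift / oxa-6π cascade).
- Key disconnection: the isoflavone C3–aryl bond is made by a 1,2-aryl shift, not by coupling. A 2'-hydroxychalcone is oxidised with Tl(III); its vanillin-derived ring moves from Cβ to Cα through a dearomatised spiro phenonium ion, and acid then closes the pyran-4-one.
- The chalcone comes from a Claisen–Schmidt condensation of O-(1,1-dimethylpropargyl)vanillin with 2,4-dihydroxyacetophenone. The propargyl ether (vanillin + 3-chloro-3-methylbut-1-yne) serves as phenol protection and as the latent chromene.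
- Ring order: both benzene rings are bought; the pyran-4-one ring forms in step 3 and the 2H-pyran ring in step 4.

Assumption: the target has no stereocentre (its only stereo-element, the ring alkene of the 2H-chromene, is necessarily cis), so it is achiral and the structure as drawn is the single compound to be made.

**Route**

Step 1
Reactants: 1 vanillin (4-hydroxy-3-methoxybenzaldehyde); 2 3-chloro-3-methylbut-1-yne
Product: 3 3-methoxy-4-[(2-methylbut-3-yn-2-yl)oxy]benzaldehyde
Conditions: 2 (1.5 equiv), K2CO3 (2 equiv), KI (10 mol %), CuI (5 mol %), acetone, reflux, 24 h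
Reagents that add atoms: none
Why: Copper-catalysed propargylic O-alkylation (Williamson-type etherification via a copper acetylide) lets the hindered tertiary chloride alkylate the acidic, electron-poor phenoxide, and the quaternary propargylic carbon cannot isomerise to an allene.

Step 2
Reactants: 3 3-methoxy-4-[(2-methylbut-3-yn-2-yl)oxy]benzaldehyde; 4 2,4-dihydroxyacetophenone
Product: 5 (E)-1-(2,4-dihydroxyphenyl)-3-{3-methoxy-4-[(2-methylbut-3-yn-2-yl)oxy]phenyl}prop-2-en-1-one
Conditions: 50 % aq KOH (12 equiv), EtOH, 0 °C to rt, 48 h; then 2 M HCl to pH 3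
Reagents that add atoms: none
Why: Claisen–Schmidt (crossed aldol) condensation of the methyl ketone enolate with the non-enolisable aldehyde, followed by E1cB dehydration, gives the thermodynamically favoured (E)-enone; no stereocentre is formed.

Step 3
Reactants: 5 (E)-1-(2,4-dihydroxyphenyl)-3-{3-methoxy-4-[(2-methylbut-3-yn-2-yl)oxy]phenyl}prop-2-en-1-one
Product: 8 7-hydroxy-3-{3-methoxy-4-[(2-methylbut-3-yn-2-yl)oxy]phenyl}-4H-chromen-4-one, via phenonium ion 6 (not isolated), via dimethyl acetal 7 (not isolated)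
Conditions: Tl(NO3)3·3H2O (1.1 equiv), MeOH, rt, 3 h; filter off TlNO3; then 10 % aq HCl (cat.), 55 °C, 2 h
Reagents that add atoms: none
Why: Tl(III)-mediated oxidative 1,2-aryl rearrangement of a 2'-hydroxychalcone: methoxythallation of the enone and loss of Tl(I) with participation of the para-alkoxyaryl ring give the dearomatised spiro phenonium ion 6, which opens to place the aryl group on Cα and is trapped by MeOH as acetal 7; acid then closes 7 onto the 2'-OH with loss of two MeOH, and no stereocentre survives.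

Step 4
Reactants: 8 7-hydroxy-3-{3-methoxy-4-[(2-methylbut-3-yn-2-yl)oxy]phenyl}-4H-chromen-4-one
Product: 12 7-hydroxy-3-(8-methoxy-2,2-dimethyl-2H-chromen-6-yl)-4H-chromen-4-one (target), via allenyl dienone 9 (not isolated), via allenylphenol 10 (not isolated), via o-quinone methide 11 (not isolated)
Conditions: PhNEt2, 190 °C, 2 h, Ar
Reagents that add atoms: none
Why: Aromatic propargyl Claisen rearrangement ([3,3]) to the only free ortho carbon dearomatises the ring to dienone 9, which enolises to 10, undergoes a 1,5-H shift to o-quinone methide 11 and closes by oxa-6π electrocyclisation to the 2,2-dimethyl-2H-chromene; the cis ring alkene is fixed by the ring and no stereocentre is formed.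

**Compound list**

1 | vanillin (4-hydroxy-3-methoxybenzaldehyde) | COc1cc(C=O)ccc1O | starting material
2 | 3-chloro-3-methylbut-1-yne | CC(C)(Cl)C#C | starting material
3 | 3-methoxy-4-[(2-methylbut-3-yn-2-yl)oxy]benzaldehyde | COc1cc(C=O)ccc1OC(C)(C)C#C | intermediate
4 | 2,4-dihydroxyacetophenone | CC(=O)c1ccc(O)cc1O | starting material
5 | (E)-1-(2,4-dihydroxyphenyl)-3-{3-methoxy-4-[(2-methylbut-3-yn-2-yl)oxy]phenyl}prop-2-en-1-one | COc1cc(/C=C/C(=O)c2ccc(O)cc2O)ccc1OC(C)(C)C#C | intermediate
6 | phenonium ion: [1-(2,4-dihydroxybenzoyl)-2,7-dimethoxyspiro[2.5]octa-4,7-dien-6-ylidene](2-methylbut-3-yn-2-yl)oxonium, nitrate counter-ion, transient mixture of stereoisomers | COC1C(C(=O)c2ccc(O)cc2O)C13C=CC(=[O+]C(C)(C)C#C)C(OC)=C3 | intermediate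
7 | 1-(2,4-dihydroxyphenyl)-3,3-dimethoxy-2-{3-methoxy-4-[(2-methylbut-3-yn-2-yl)oxy]phenyl}propan-1-one (racemic) | COc1cc(C(C(OC)OC)C(=O)c2ccc(O)cc2O)ccc1OC(C)(C)C#C | intermediate
8 | 7-hydroxy-3-{3-methoxy-4-[(2-methylbut-3-yn-2-yl)oxy]phenyl}-4H-chromen-4-one | COc1cc(-c2coc3cc(O)ccc3c2=O)ccc1OC(C)(C)C#C | intermediate
9 | 7-hydroxy-3-[5-methoxy-3-(3-methylbuta-1,2-dien-1-yl)-4-oxocyclohexa-1,5-dien-1-yl]-4H-chromen-4-one (racemic) | COC1=CC(-c2coc3cc(O)ccc3c2=O)=CC(C=C=C(C)C)C1=O | intermediate
10 | 7-hydroxy-3-[4-hydroxy-3-methoxy-5-(3-methylbuta-1,2-dien-1-yl)phenyl]-4H-chromen-4-one | COc1cc(-c2coc3cc(O)ccc3c2=O)cc(C=C=C(C)C)c1O | intermediate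
11 | 7-hydroxy-3-[(3Z)-5-methoxy-3-(3-methylbut-2-en-1-ylidene)-4-oxocyclohexa-1,5-dien-1-yl]-4H-chromen-4-one | CC(C)=C/C=C1/C=C(-c2coc3cc(O)ccc3c2=O)C=C(OC)C1=O | intermediate
12 | 7-hydroxy-3-(8-methoxy-2,2-dimethyl-2H-chromen-6-yl)-4H-chromen-4-one | COc1cc(-c2coc3cc(O)ccc3c2=O)cc2c1OC(C)(C)C=C2 | target

**Step count and risks**

Total steps: 4. Longest linear sequence: 4 (from vanillin 1).

Steps most likely to fail, most risky first:

Step 3. Tl(III) may oxythallate the terminal alkyne or oxidise the free 4'-phenol. The tert-alkoxy donor, twisted by the ortho methoxy group, may also migrate slowly enough for aurone formation to compete, and the tertiary propargyl ether must survive the acid stage. The fallback sets out from 5 and changes both substrate class and oxidant. Heating 5 with NaOAc in EtOH closes it by oxa-Michael addition to the flavanone 7-hydroxy-2-{3-methoxy-4-[(2-methylbut-3-yn-2-yl)oxy]phenyl}-2,3-dihydro-4H-chromen-4-one F1 (racemic). Treating this with PhI(OH)OTs in MeCN makes the ketone enol attack iodine(III), and the 2-aryl group shifts to C3 with loss of PhI, without thallium or methanol. The fallback comes back to the route at 8.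

Step 4. At 190 °C allenylphenol 10 can close 5-exo to a benzofuran, and the free 7-hydroxychromone may degrade. The fallback sets out from 8 and builds the pyran ring by a prenylphenol route. Lindlar semi-hydrogenation (H2, Pd/CaCO3/Pb, quinoline, EtOAc) gives the allyl ether 7-hydroxy-3-{3-methoxy-4-[(2-methylbut-3-en-2-yl)oxy]phenyl}-4H-chromen-4-one F2. An aromatic Claisen rearrangement at about 130 °C in PhNEt2 gives the ortho-prenylphenol 7-hydroxy-3-[4-hydroxy-3-methoxy-5-(3-methylbut-2-en-1-yl)phenyl]-4H-chromen-4-one F3. Oxidative cyclisation with DDQ in benzene at reflux then closes the chromene, and the fallback comes back to the route at 12.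

Step 2. The dianion of 4 enolises poorly, so the condensation can stall, 3 can undergo Cannizzaro disproportionation, and the product can partly cyclise to the flavanone on acidification. The fallback sets out from 4 and uses a protected ketone. MOMCl with K2CO3 in acetone alkylates only the non-chelated 4-OH to give 1-[2-hydroxy-4-(methoxymethoxy)phenyl]ethan-1-one F4. Its mono-anion condenses cleanly with 3 (KOH, EtOH) to (E)-1-[2-hydroxy-4-(methoxymethoxy)phenyl]-3-{3-methoxy-4-[(2-methylbut-3-yn-2-yl)oxy]phenyl}prop-2-en-1-one F5. Tl(NO3)3 in MeOH rearranges this to 1-[2-hydroxy-4-(methoxymethoxy)phenyl]-3,3-dimethoxy-2-{3-methoxy-4-[(2-methylbut-3-yn-2-yl)oxy]phenyl}propan-1-one F6, now with the 4'-oxygen masked. HCl in MeOH at 55 °C removes the MOM group and closes the pyranone in one operation, so the fallback bypasses 5 and comes back to the route at 8.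

**Further compounds**

F1 | step 3 | 7-hydroxy-2-{3-methoxy-4-[(2-methylbut-3-yn-2-yl)oxy]phenyl}-2,3-dihydro-4H-chromen-4-one (racemic) | COc1cc(C2CC(=O)c3ccc(O)cc3O2)ccc1OC(C)(C)C#C
F2 | step 4 | 7-hydroxy-3-{3-methoxy-4-[(2-methylbut-3-en-2-yl)oxy]phenyl}-4H-chromen-4-one | COc1cc(-c2coc3cc(O)ccc3c2=O)ccc1OC(C)(C)C=C
F3 | step 4 | 7-hydroxy-3-[4-hydroxy-3-methoxy-5-(3-methylbut-2-en-1-yl)phenyl]-4H-chromen-4-one | COc1cc(-c2coc3cc(O)ccc3c2=O)cc(CC=C(C)C)c1O
F4 | step 2 | 1-[2-hydroxy-4-(methoxymethoxy)phenyl]ethan-1-one | CC(=O)c1ccc(OCOC)cc1O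
F5 | step 2 | (E)-1-[2-hydroxy-4-(methoxymethoxy)phenyl]-3-{3-methoxy-4-[(2-methylbut-3-yn-2-yl)oxy]phenyl}prop-2-en-1-one | COCOc1ccc(C(=O)/C=C/c2ccc(OC(C)(C)C#C)c(OC)c2)c(O)c1
F6 | step 2 | 1-[2-hydroxy-4-(methoxymethoxy)phenyl]-3,3-dimethoxy-2-{3-methoxy-4-[(2-methylbut-3-yn-2-yl)oxy]phenyl}propan-1-one (racemic) | COCOc1ccc(C(=O)C(C(OC)OC)c2ccc(OC(C)(C)C#C)c(OC)c2)c(O)c1
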